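**Plan**

- Retrosynthesis: the fourteen O–Si bonds and the C6′ ketal are cut first, then the ester C–O bond at O3 of the terminal catechin together with the C1′–C2′ bond of the cyclohexene ring, then the two C4–C8 interflavan bonds, and last the cycloheptenedione back to cycloheptane-1,2-dione.
- Enabling feature: O3 on ring C of the terminal unit carries a carboxyl carbon that sits on the tertiary carbinol C1′, which lies between the alkene carbon C2′ and the ketone carbon C6′ of the six-membered ring. Such a 1-hydroxycycloalkane-1-carboxylate is what a seven-membered 1,2-dione gives when an alkoxide adds and the ring contracts.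
- Forward: silylated (+)-catechin units are joined 4α→8, a silylated (−)-epicatechin unit is added 4β→8 to give a trimer whose only free hydroxyl is the terminal 3-OH, and 3,3-dimethoxycyclohept-6-ene-1,2-dione is made in four steps. The benzilic ester rearrangement then forms the ester and the cyclohexene ring in one operation; ketal hydrolysis and desilylation finish.
- Stereochemistry: C2 and C3 of the three units come from the natural flavan-3-ols, each C4 from arene attack anti to the neighbouring 3-silyloxy group (3,4-trans), and C1′ from a chiral copper–bisoxazoline chelate in the rearrangement, with the 1′-epimer to be removed by chromatography.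

Key step: step 13

TBS = tert-butyldimethylsilyl. Assumption: the 4-(2-ethoxyethoxy) acetals are drawn as their 2,4-trans (4β) epimers; this centre is lost on ionisation, so either epimer serves.

**Route**

Step 1
Reactants: 1 (+)-catechin
Product: 2 5,7,3′,4′-tetra-O-TBS-(+)-catechin (2R,3S; 3-OH free)
Conditions: TBSCl (4.4 equiv), imidazole, DMF, 0 °C → rt
Reagents that add atoms: tert-butyldimethylsilyl chloride, CC(C)(C)[Si](C)(C)Cl
Why: Silyl ether formation with TBSCl/imidazole takes the four phenols much faster than the hindered secondary 3-OH, so a controlled amount of chloride should leave that hydroxyl free.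

Step 2
Reactants: 2 5,7,3′,4′-tetra-O-TBS-(+)-catechin
Product: 3 3,5,7,3′,4′-penta-O-TBS-(+)-catechin
Conditions: TBSOTf, 2,6-lutidine, CH2Cl2, 0 °C → rt
Reagents that add atoms: tert-butyldimethylsilyl triflate, CC(C)(C)[Si](C)(C)OS(=O)(=O)C(F)(F)F
Why: Silylation of the hindered secondary alcohol with the silyl triflate caps O3 of the future middle unit, so that only the terminal unit keeps a hydroxyl later.

Step 3
Reactants: 3 3,5,7,3′,4′-penta-O-TBS-(+)-catechin
Product: 4 4β-(2-ethoxyethoxy)-3,5,7,3′,4′-penta-O-TBS-(+)-catechin (2,4-trans acetal)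
Conditions: DDQ (2 equiv), 2-ethoxyethanol, CH2Cl2, rt
Reagents that add atoms: 2-ethoxyethanol, CCOCCO
Why: DDQ benzylic oxidation removes hydride from C4, which is activated by the 5,7-disilyloxy ring A, and the quinone methide cation is captured by the alcohol to install the leaving group for the coupling.

Step 4
Reactants: 4 4β-(2-ethoxyethoxy)-3,5,7,3′,4′-penta-O-TBS-(+)-catechin, 2 5,7,3′,4′-tetra-O-TBS-(+)-catechin
Product: 5 3,5,7,3′,4′-penta-O-TBS-catechin-(4α→8)-5,7,3′,4′-tetra-O-TBS-catechin (lower 3-OH free)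
Conditions: TMSOTf (0.1 equiv), CH2Cl2, −78 °C, 4 added slowly to 2 (4 equiv)
Reagents that add atoms: none
Why: In this Lewis-acid-promoted flavan-4-yl cation arylation (Friedel–Crafts-type interflavan coupling) C8 of 2, less hindered than C6 between two silyloxy groups, attacks the cation anti to the 3-OTBS group and sets the 3,4-trans (4α) centre, while excess nucleophile and slow addition hold back self-condensation of 4.

Step 5
Reactants: 6 (−)-epicatechin
Product: 7 5,7,3′,4′-tetra-O-TBS-(−)-epicatechin (2R,3R; 3-OH free)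
Conditions: TBSCl (4.4 equiv), imidazole, DMF, 0 °C → rt
Reagents that add atoms: tert-butyldimethylsilyl chloride, CC(C)(C)[Si](C)(C)Cl
Why: The same phenol-selective silyl ether formation applies, the axial 3-OH of epicatechin being even slower to silylate than that of catechin.

Step 6
Reactants: 7 5,7,3′,4′-tetra-O-TBS-(−)-epicatechin
Product: 8 3,5,7,3′,4′-penta-O-TBS-(−)-epicatechin
Conditions: TBSOTf, 2,6-lutidine, CH2Cl2, 0 °C → rt
Reagents that add atoms: tert-butyldimethylsilyl triflate, CC(C)(C)[Si](C)(C)OS(=O)(=O)C(F)(F)F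
Why: Silyl triflate silylation of the axial secondary alcohol protects O3 of the top unit and adds a bulky group that will shield the α-face of C4.

Step 7
Reactants: 8 3,5,7,3′,4′-penta-O-TBS-(−)-epicatechin
Product: 9 4β-(2-ethoxyethoxy)-3,5,7,3′,4′-penta-O-TBS-(−)-epicatechin (2,4-trans acetal)
Conditions: DDQ (2 equiv), 2-ethoxyethanol, CH2Cl2, rt
Reagents that add atoms: 2-ethoxyethanol, CCOCCO
Why: DDQ benzylic oxidation at C4 with capture of the cation by the alcohol, from the face opposite the 2-aryl and 3-silyloxy groups, gives the activated top unit.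

Step 8
Reactants: 9 4β-(2-ethoxyethoxy)-3,5,7,3′,4′-penta-O-TBS-(−)-epicatechin, 5 3,5,7,3′,4′-penta-O-TBS-catechin-(4α→8)-5,7,3′,4′-tetra-O-TBS-catechin
Product: 10 3,5,7,3′,4′-penta-O-TBS-epicatechin-(4β→8)-3,5,7,3′,4′-penta-O-TBS-catechin-(4α→8)-5,7,3′,4′-tetra-O-TBS-catechin (terminal 3-OH free)
Conditions: TMSOTf (0.1 equiv), CH2Cl2, −78 → −40 °C, 9 added slowly to 5 (2 equiv, excess recovered)
Reagents that add atoms: none
Why: In the same TMSOTf-promoted cation arylation the free C8 of the upper unit of 5 is the least hindered nucleophilic site (every remaining C6 lies between two silyloxy groups), and it attacks the epicatechin cation from the β-face anti to both the 2-aryl and 3-OTBS groups, setting the 4β (3,4-trans) centre.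

Step 9
Reactants: 11 cycloheptane-1,2-dione
Product: 12 2,2-dimethoxycycloheptan-1-one
Conditions: HC(OMe)3, MeOH, TsOH·H2O (cat.), rt
Reagents that add atoms: trimethyl orthoformate, COC(OC)OC; methanol, CO
Why: Acid-catalysed ketalisation with an orthoester as water scavenger should stop at the mono-ketal, because the first ketal inductively deactivates the neighbouring carbonyl.

Step 10
Reactants: 12 2,2-dimethoxycycloheptan-1-one
Product: 13 3,3-dimethoxycycloheptane-1,2-dione (may be handled as its enol tautomer)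
Conditions: SeO2 (1.2 equiv), 1,4-dioxane, trace H2O, 80 °C
Reagents that add atoms: selenium dioxide, O=[Se]=O
Why: Riley oxidation converts the only α-methylene of the ketone into a carbonyl through the enol, and the α-keto ketal is deactivated towards hydrolysis by the weakly acidic medium.

Step 11
Reactants: 13 3,3-dimethoxycycloheptane-1,2-dione
Product: 14 7,7-dimethoxy-2-(trimethylsilyloxy)cyclohept-2-en-1-one
Conditions: TMSCl, Et3N, CH2Cl2, 0 °C → rt
Reagents that add atoms: chlorotrimethylsilane, C[Si](C)(C)Cl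
Why: O-silylation of the enol form of the dione, which can enolise only away from the ketal, gives the silyl enol ether needed for dehydrogenation.

Step 12
Reactants: 14 7,7-dimethoxy-2-(trimethylsilyloxy)cyclohept-2-en-1-one
Product: 15 3,3-dimethoxycyclohept-6-ene-1,2-dione
Conditions: Pd(OAc)2 (1.05 equiv), MeCN, rt; used at once
Reagents that add atoms: none
Why: Saegusa–Ito oxidation (palladation at C3 of the silyl enol ether, then β-hydride elimination towards C4) introduces the ring alkene under near-neutral conditions that should not isomerise the ene-dione towards a tropolone.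

Step 13
Reactants: 10 tetradeca-O-TBS trimer with free terminal 3-OH, 15 3,3-dimethoxycyclohept-6-ene-1,2-dione
Product: 17 tetradeca-O-TBS trimer 3-O-[(1S)-1-hydroxy-6,6-dimethoxycyclohex-2-ene-1-carboxylate], via copper-bound hemiketal 16 (not isolated)
Conditions: Cu(OTf)2 (1.1 equiv), 2,2′-isopropylidenebis(4-tert-butyl-2-oxazoline) (1.2 equiv; ligand antipode chosen for 17), 15 (3 equiv), i-Pr2NEt (1.2 equiv), 4 Å MS, CH2Cl2, −40 → 0 °C
Reagents that add atoms: none
Why: Proposed new method: the copper-bound O3 alkoxide of 10 adds to the enone carbonyl C1 of the chelated dione to give hemiketal 16, whose alkoxide oxygen stays in the chelate while the vinylic ring carbon C7 shifts from C1 to the Lewis-acid-activated carbonyl C2, so that C1 leaves the ring as the ester carbonyl and C2 becomes the tertiary carbinol C1′ (ester C–O and C1′–C2′ bonds formed, with the change of a ketone into an ester as driving force). The closest known reactions are the benzilic ester rearrangement of cyclic 1,2-diones with simple alkoxides, which contracts the ring to a 1-hydroxycycloalkane-1-carboxylate, and the Lewis-acid-catalysed α-ketol rearrangement; neither has been run with a hindered secondary carbinol of this kind or with this ene-dione. The cyclohexene ring is not closed by a cyclisation but arises from the cycloheptene ring through this [1,2]-shift (contraction from seven to six members). C1′ is to be set by the chiral copper–bisoxazoline chelate: in the syn-chelated hemiketal the face of C1 taken by the alkoxide fixes the face of C2 reached by C7; which ligand antipode gives 1′S must be settled by trial, and since the stereocentres of 10 give only a weak bias the 1′-epimer is expected as a minor product to be separated on silica. The step needs site selectivity for C1 over C2 (attack at C2 with the same facial bias would lead to the other epimer), which the quaternary C(OMe)2 carbon flanking C2 should provide. It must also outrun hydride transfer from the carbinol C–H and isomerisation of 15 towards a tropolone, which is why a weak amine base, low temperature and no free alkali alkoxide are chosen; these conditions also leave the aryl silyl ethers untouched.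

Step 14
Reactants: 17 tetradeca-O-TBS trimer 3-O-[(1S)-1-hydroxy-6,6-dimethoxycyclohex-2-ene-1-carboxylate]
Product: 18 tetradeca-O-TBS trimer 3-O-[(1S)-1-hydroxy-6-oxocyclohex-2-ene-1-carboxylate]
Conditions: TsOH·H2O (0.2 equiv), acetone–H2O (10:1), rt
Reagents that add atoms: water, O
Why: Acid-catalysed ketal hydrolysis unmasks the C6′ ketone, the β-keto ester being stable to acid and the silyl ethers and interflavan bonds of the fully silylated trimer being expected to tolerate catalytic sulfonic acid at room temperature.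

Step 15
Reactants: 18 tetradeca-O-TBS trimer 3-O-[(1S)-1-hydroxy-6-oxocyclohex-2-ene-1-carboxylate]
Product: 19 CNP0159807.2, epicatechin-(4β→8)-catechin-(4α→8)-catechin 3-O-[(1S)-1-hydroxy-6-oxocyclohex-2-ene-1-carboxylate]
Conditions: HF·pyridine, pyridine, THF, 0 °C → rt; Sephadex LH-20
Reagents that add atoms: none
Why: Fluoride-mediated global desilylation with pyridine-buffered HF should cleave the twelve aryl and two secondary silyl ethers under weakly acidic conditions that spare the base-labile β-keto ester, the ring alkene and the interflavan bonds.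

**Compound list**

1 | (+)-catechin | O[C@H]1Cc2c(O)cc(O)cc2O[C@@H]1c1ccc(O)c(O)c1 | starting material
2 | 5,7,3′,4′-tetra-O-TBS-(+)-catechin | O[C@H]1Cc2c(O[Si](C)(C)C(C)(C)C)cc(O[Si](C)(C)C(C)(C)C)cc2O[C@@H]1c1ccc(O[Si](C)(C)C(C)(C)C)c(O[Si](C)(C)C(C)(C)C)c1 | intermediate
3 | 3,5,7,3′,4′-penta-O-TBS-(+)-catechin | CC(C)(C)[Si](C)(C)O[C@H]1Cc2c(O[Si](C)(C)C(C)(C)C)cc(O[Si](C)(C)C(C)(C)C)cc2O[C@@H]1c1ccc(O[Si](C)(C)C(C)(C)C)c(O[Si](C)(C)C(C)(C)C)c1 | intermediate
4 | 4β-(2-ethoxyethoxy)-3,5,7,3′,4′-penta-O-TBS-(+)-catechin | CCOCCO[C@H]1c2c(O[Si](C)(C)C(C)(C)C)cc(O[Si](C)(C)C(C)(C)C)cc2O[C@H](c2ccc(O[Si](C)(C)C(C)(C)C)c(O[Si](C)(C)C(C)(C)C)c2)[C@H]1O[Si](C)(C)C(C)(C)C | intermediate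
5 | 3,5,7,3′,4′-penta-O-TBS-catechin-(4α→8)-5,7,3′,4′-tetra-O-TBS-catechin (lower 3-OH free) | O[C@H]1Cc2c(O[Si](C)(C)C(C)(C)C)cc(O[Si](C)(C)C(C)(C)C)c([C@@H]3c4c(O[Si](C)(C)C(C)(C)C)cc(O[Si](C)(C)C(C)(C)C)cc4O[C@H](c4ccc(O[Si](C)(C)C(C)(C)C)c(O[Si](C)(C)C(C)(C)C)c4)[C@H]3O[Si](C)(C)C(C)(C)C)c2O[C@@H]1c1ccc(O[Si](C)(C)C(C)(C)C)c(O[Si](C)(C)C(C)(C)C)c1 | intermediate
6 | (−)-epicatechin | O[C@@H]1Cc2c(O)cc(O)cc2O[C@@H]1c1ccc(O)c(O)c1 | starting material
7 | 5,7,3′,4′-tetra-O-TBS-(−)-epicatechin | O[C@@H]1Cc2c(O[Si](C)(C)C(C)(C)C)cc(O[Si](C)(C)C(C)(C)C)cc2O[C@@H]1c1ccc(O[Si](C)(C)C(C)(C)C)c(O[Si](C)(C)C(C)(C)C)c1 | intermediate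
8 | 3,5,7,3′,4′-penta-O-TBS-(−)-epicatechin | CC(C)(C)[Si](C)(C)O[C@@H]1Cc2c(O[Si](C)(C)C(C)(C)C)cc(O[Si](C)(C)C(C)(C)C)cc2O[C@@H]1c1ccc(O[Si](C)(C)C(C)(C)C)c(O[Si](C)(C)C(C)(C)C)c1 | intermediate
9 | 4β-(2-ethoxyethoxy)-3,5,7,3′,4′-penta-O-TBS-(−)-epicatechin | CCOCCO[C@H]1c2c(O[Si](C)(C)C(C)(C)C)cc(O[Si](C)(C)C(C)(C)C)cc2O[C@H](c2ccc(O[Si](C)(C)C(C)(C)C)c(O[Si](C)(C)C(C)(C)C)c2)[C@@H]1O[Si](C)(C)C(C)(C)C | intermediate
10 | tetradeca-O-TBS trimer, epicatechin-(4β→8)-catechin-(4α→8)-catechin with free 3-OH on the terminal unit | O[C@H]1Cc2c(O[Si](C)(C)C(C)(C)C)cc(O[Si](C)(C)C(C)(C)C)c([C@@H]3c4c(O[Si](C)(C)C(C)(C)C)cc(O[Si](C)(C)C(C)(C)C)c([C@H]5c6c(O[Si](C)(C)C(C)(C)C)cc(O[Si](C)(C)C(C)(C)C)cc6O[C@H](c6ccc(O[Si](C)(C)C(C)(C)C)c(O[Si](C)(C)C(C)(C)C)c6)[C@@H]5O[Si](C)(C)C(C)(C)C)c4O[C@H](c4ccc(O[Si](C)(C)C(C)(C)C)c(O[Si](C)(C)C(C)(C)C)c4)[C@H]3O[Si](C)(C)C(C)(C)C)c2O[C@@H]1c1ccc(O[Si](C)(C)C(C)(C)C)c(O[Si](C)(C)C(C)(C)C)c1 | intermediate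
11 | cycloheptane-1,2-dione | O=C1CCCCCC1=O | starting material
12 | 2,2-dimethoxycycloheptan-1-one | COC1(OC)CCCCCC1=O | intermediate
13 | 3,3-dimethoxycycloheptane-1,2-dione | COC1(OC)CCCCC(=O)C1=O | intermediate
14 | 7,7-dimethoxy-2-(trimethylsilyloxy)cyclohept-2-en-1-one | COC1(OC)CCCC=C(O[Si](C)(C)C)C1=O | intermediate
15 | 3,3-dimethoxycyclohept-6-ene-1,2-dione | COC1(OC)CCC=CC(=O)C1=O | intermediate
16 | O3-(1-hydroxy-6,6-dimethoxy-7-oxocyclohept-2-en-1-yl) hemiketal of 10 (formed at the enone carbonyl of 15, held as its copper alkoxide) | COC1(OC)CCC=C[C@](O)(C1=O)O[C@H]1Cc2c(O[Si](C)(C)C(C)(C)C)cc(O[Si](C)(C)C(C)(C)C)c([C@@H]3c4c(O[Si](C)(C)C(C)(C)C)cc(O[Si](C)(C)C(C)(C)C)c([C@H]5c6c(O[Si](C)(C)C(C)(C)C)cc(O[Si](C)(C)C(C)(C)C)cc6O[C@H](c6ccc(O[Si](C)(C)C(C)(C)C)c(O[Si](C)(C)C(C)(C)C)c6)[C@@H]5O[Si](C)(C)C(C)(C)C)c4O[C@H](c4ccc(O[Si](C)(C)C(C)(C)C)c(O[Si](C)(C)C(C)(C)C)c4)[C@H]3O[Si](C)(C)C(C)(C)C)c2O[C@@H]1c1ccc(O[Si](C)(C)C(C)(C)C)c(O[Si](C)(C)C(C)(C)C)c1 | intermediate (not isolated)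
17 | tetradeca-O-TBS trimer 3-O-[(1S)-1-hydroxy-6,6-dimethoxycyclohex-2-ene-1-carboxylate] (ester on O3 of the terminal catechin) | COC1(OC)CCC=C[C@@]1(O)C(=O)O[C@H]1Cc2c(O[Si](C)(C)C(C)(C)C)cc(O[Si](C)(C)C(C)(C)C)c([C@@H]3c4c(O[Si](C)(C)C(C)(C)C)cc(O[Si](C)(C)C(C)(C)C)c([C@H]5c6c(O[Si](C)(C)C(C)(C)C)cc(O[Si](C)(C)C(C)(C)C)cc6O[C@H](c6ccc(O[Si](C)(C)C(C)(C)C)c(O[Si](C)(C)C(C)(C)C)c6)[C@@H]5O[Si](C)(C)C(C)(C)C)c4O[C@H](c4ccc(O[Si](C)(C)C(C)(C)C)c(O[Si](C)(C)C(C)(C)C)c4)[C@H]3O[Si](C)(C)C(C)(C)C)c2O[C@@H]1c1ccc(O[Si](C)(C)C(C)(C)C)c(O[Si](C)(C)C(C)(C)C)c1 | intermediate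
18 | tetradeca-O-TBS trimer 3-O-[(1S)-1-hydroxy-6-oxocyclohex-2-ene-1-carboxylate] | O=C1CCC=C[C@@]1(O)C(=O)O[C@H]1Cc2c(O[Si](C)(C)C(C)(C)C)cc(O[Si](C)(C)C(C)(C)C)c([C@@H]3c4c(O[Si](C)(C)C(C)(C)C)cc(O[Si](C)(C)C(C)(C)C)c([C@H]5c6c(O[Si](C)(C)C(C)(C)C)cc(O[Si](C)(C)C(C)(C)C)cc6O[C@H](c6ccc(O[Si](C)(C)C(C)(C)C)c(O[Si](C)(C)C(C)(C)C)c6)[C@@H]5O[Si](C)(C)C(C)(C)C)c4O[C@H](c4ccc(O[Si](C)(C)C(C)(C)C)c(O[Si](C)(C)C(C)(C)C)c4)[C@H]3O[Si](C)(C)C(C)(C)C)c2O[C@@H]1c1ccc(O[Si](C)(C)C(C)(C)C)c(O[Si](C)(C)C(C)(C)C)c1 | intermediate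
19 | CNP0159807.2, epicatechin-(4β→8)-catechin-(4α→8)-catechin 3-O-[(1S)-1-hydroxy-6-oxocyclohex-2-ene-1-carboxylate] | O=C1CCC=C[C@@]1(O)C(=O)O[C@H]1Cc2c(O)cc(O)c([C@@H]3c4c(O)cc(O)c([C@H]5c6c(O)cc(O)cc6O[C@H](c6ccc(O)c(O)c6)[C@@H]5O)c4O[C@H](c4ccc(O)c(O)c4)[C@H]3O)c2O[C@@H]1c1ccc(O)c(O)c1 | target

**Step count and risks**

Total step count: 15. Longest linear sequence: 8 steps (steps 1, 2, 3, 4, 8, 13, 14, 15, from (+)-catechin 1 to 19).

Steps most likely to fail:

1. Step 13 (new method). Hemiketal formation at the crowded carbinol may be slower than isomerisation of the ene-dione towards a tropolone or conjugate addition to it. The carbinol C–H may be transferred as hydride to the dione. The facial selectivity of the shift may be low. Fallback by known chemistry, setting out from 10 and rejoining the route at 18: Birch reduction of commercial 2-methoxybenzoic acid (Li, NH3, t-BuOH, THF, −78 °C) should give 2-methoxycyclohexa-2,5-diene-1-carboxylic acid F1. Carbodiimide esterification with 10 (EDC, DMAP, CH2Cl2) gives the dienyl ester F2, whose epimers at the α-carbon are of no consequence. Deprotonation with KHMDS at −78 °C and hydroxylation of the cross-conjugated ester enolate with a (camphorsulfonyl)oxaziridine, chosen for the 1′S sense and followed by separation of the epimer, gives the 1′-hydroxy enol ether F3. Oxalic acid in wet THF then hydrolyses the methyl enol ether to the C6′ ketone 18.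

2. Step 8. The activated top unit may condense with itself through its own free C8. Attack may occur at a C6 position of the dimer. The coupling may be sluggish because of the many silyl groups around both reacting carbons. Fallback with a C8 cap, setting out from 8 and rejoining at 10: bromination of 8 with NBS (CH2Cl2, −78 °C) should give 8-bromo-3,5,7,3′,4′-penta-O-TBS-epicatechin F4. DDQ and 2-ethoxyethanol convert it into the 8-bromo 4β-(2-ethoxyethoxy) acetal F5, which can no longer act as a nucleophile and can be coupled with a near-equimolar amount of 5 (TMSOTf, CH2Cl2, −78 °C) to the 8-bromo trimer F6. Hydrogenolysis of the aryl bromide (H2, Pd/C, Et3N, EtOAc) then returns 10.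

3. Step 12. Palladation of the electron-poor silyl enol ether may be slow, and the ene-dione may be oxidised further or aromatise with loss of methanol during the reaction or isolation. Fallback through a selenoxide, setting out from 13 and rejoining at 15: selenenylation of the enolisable dione with PhSeCl (EtOAc, rt) should give 3,3-dimethoxy-7-(phenylselanyl)cycloheptane-1,2-dione F7. Ozone at −78 °C in CH2Cl2 then oxidises selenium only, and warming to 0 °C brings about syn-elimination of the selenoxide to 15 without metal or base.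

**Further compounds**

F1 | step 13 | 2-methoxycyclohexa-2,5-diene-1-carboxylic acid (racemic) | COC1=CCC=CC1C(=O)O
F2 | step 13 | tetradeca-O-TBS trimer 3-O-(2-methoxycyclohexa-2,5-diene-1-carboxylate), epimers at the acyl α-carbon | COC1=CCC=CC1C(=O)O[C@H]1Cc2c(O[Si](C)(C)C(C)(C)C)cc(O[Si](C)(C)C(C)(C)C)c([C@@H]3c4c(O[Si](C)(C)C(C)(C)C)cc(O[Si](C)(C)C(C)(C)C)c([C@H]5c6c(O[Si](C)(C)C(C)(C)C)cc(O[Si](C)(C)C(C)(C)C)cc6O[C@H](c6ccc(O[Si](C)(C)C(C)(C)C)c(O[Si](C)(C)C(C)(C)C)c6)[C@@H]5O[Si](C)(C)C(C)(C)C)c4O[C@H](c4ccc(O[Si](C)(C)C(C)(C)C)c(O[Si](C)(C)C(C)(C)C)c4)[C@H]3O[Si](C)(C)C(C)(C)C)c2O[C@@H]1c1ccc(O[Si](C)(C)C(C)(C)C)c(O[Si](C)(C)C(C)(C)C)c1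
F3 | step 13 | tetradeca-O-TBS trimer 3-O-[(1S)-1-hydroxy-2-methoxycyclohexa-2,5-diene-1-carboxylate] | COC1=CCC=C[C@@]1(O)C(=O)O[C@H]1Cc2c(O[Si](C)(C)C(C)(C)C)cc(O[Si](C)(C)C(C)(C)C)c([C@@H]3c4c(O[Si](C)(C)C(C)(C)C)cc(O[Si](C)(C)C(C)(C)C)c([C@H]5c6c(O[Si](C)(C)C(C)(C)C)cc(O[Si](C)(C)C(C)(C)C)cc6O[C@H](c6ccc(O[Si](C)(C)C(C)(C)C)c(O[Si](C)(C)C(C)(C)C)c6)[C@@H]5O[Si](C)(C)C(C)(C)C)c4O[C@H](c4ccc(O[Si](C)(C)C(C)(C)C)c(O[Si](C)(C)C(C)(C)C)c4)[C@H]3O[Si](C)(C)C(C)(C)C)c2O[C@@H]1c1ccc(O[Si](C)(C)C(C)(C)C)c(O[Si](C)(C)C(C)(C)C)c1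
F4 | step 8 | 8-bromo-3,5,7,3′,4′-penta-O-TBS-(−)-epicatechin | CC(C)(C)[Si](C)(C)O[C@@H]1Cc2c(O[Si](C)(C)C(C)(C)C)cc(O[Si](C)(C)C(C)(C)C)c(Br)c2O[C@@H]1c1ccc(O[Si](C)(C)C(C)(C)C)c(O[Si](C)(C)C(C)(C)C)c1
F5 | step 8 | 8-bromo-4β-(2-ethoxyethoxy)-3,5,7,3′,4′-penta-O-TBS-(−)-epicatechin | CCOCCO[C@H]1c2c(O[Si](C)(C)C(C)(C)C)cc(O[Si](C)(C)C(C)(C)C)c(Br)c2O[C@H](c2ccc(O[Si](C)(C)C(C)(C)C)c(O[Si](C)(C)C(C)(C)C)c2)[C@@H]1O[Si](C)(C)C(C)(C)C
F6 | step 8 | tetradeca-O-TBS trimer with bromine on C8 of the top epicatechin unit (terminal 3-OH free) | O[C@H]1Cc2c(O[Si](C)(C)C(C)(C)C)cc(O[Si](C)(C)C(C)(C)C)c([C@@H]3c4c(O[Si](C)(C)C(C)(C)C)cc(O[Si](C)(C)C(C)(C)C)c([C@H]5c6c(O[Si](C)(C)C(C)(C)C)cc(O[Si](C)(C)C(C)(C)C)c(Br)c6O[C@H](c6ccc(O[Si](C)(C)C(C)(C)C)c(O[Si](C)(C)C(C)(C)C)c6)[C@@H]5O[Si](C)(C)C(C)(C)C)c4O[C@H](c4ccc(O[Si](C)(C)C(C)(C)C)c(O[Si](C)(C)C(C)(C)C)c4)[C@H]3O[Si](C)(C)C(C)(C)C)c2O[C@@H]1c1ccc(O[Si](C)(C)C(C)(C)C)c(O[Si](C)(C)C(C)(C)C)c1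
F7 | step 12 | 3,3-dimethoxy-7-(phenylselanyl)cycloheptane-1,2-dione (racemic) | COC1(OC)CCCC([Se]c2ccccc2)C(=O)C1=O
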